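**Retrosynthetic overview**
1. Last step: one BCl3 treatment frees both phenols of 1-(2,6-dimethoxyphenyl)-9-[4-(benzyloxy)phenyl]nonan-1-one. It cleaves one ortho-OMe of ring A by chelation and the OBn of ring B.
2. Key disconnection, C2–C3 of the chain: ArCO–CH2(+) (enolonium equivalent, an α-bromo ketone) plus (−)CH2(CH2)6Ar' (a B-alkyl-9-BBN), joined by a boron-ate 1,2-shift. Both carbons are natural nucleophiles.
3. The α-bromo ketone comes from 2',6'-dimethoxyacetophenone. The borane comes from 1-(benzyloxy)-4-(hept-6-enyl)benzene, made from the 4-(benzyloxy)phenyl Grignard reagent and 7-bromohept-1-ene.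
4. No ring is formed, because ring A and ring B are bought intact. The route is convergent: two one-step fragments, then two common steps.

Assumption: the target has no stereocentre and no stereogenic double bond (it is achiral), so there is no enantiomer to select and no step needs stereocontrol.

**Step 1**
Reactants: 1 1-(benzyloxy)-4-bromobenzene; 2 7-bromohept-1-ene
Product: 4 1-(benzyloxy)-4-(hept-6-en-1-yl)benzene, via aryl Grignard reagent 3 (not isolated)
Conditions: Mg, THF, reflux; then 2, Li2CuCl4 (3 mol %), THF, 0 °C to rt
Reagents that add atoms: none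
Why: Kochi-type copper-catalysed Grignard–alkyl halide cross-coupling, in which the aryl cuprate formed from 3 displaces the primary bromide of 2 without touching the terminal alkene or the benzyl ether, and no stereocentre is created.

**Step 2**
Reactants: 5 1-(2,6-dimethoxyphenyl)ethan-1-one
Product: 6 2-bromo-1-(2,6-dimethoxyphenyl)ethan-1-one
Conditions: CuBr2 (2.0 equiv), EtOAc/CHCl3 1:1, reflux
Reagents that add atoms: CuBr2 (copper dibromide), [Cu+2].[Br-].[Br-]
Why: King–Ostrum α-bromination, in which CuBr2 brominates the copper-bound enol of the methyl ketone at the α-carbon rather than the ring, turning the normally nucleophilic α-carbon into an electrophilic acyl-CH2(+) equivalent, with exactly 2.0 equiv limiting dibromination and no stereocentre formed.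

**Step 3**
Reactants: 4 1-(benzyloxy)-4-(hept-6-en-1-yl)benzene; 6 2-bromo-1-(2,6-dimethoxyphenyl)ethan-1-one
Product: 9 1-(2,6-dimethoxyphenyl)-9-[4-(benzyloxy)phenyl]nonan-1-one, via B-alkyl-9-BBN 7 (not isolated), via bromo borate complex 8 (not isolated)
Conditions: 4, 9-BBN (1.05 equiv), THF, 0 °C to rt; then 6, 0 °C; then KOt-Bu/2,6-di-tert-butylphenol (1.0 equiv each, premixed in THF), dropwise, 0 °C to rt; aq. NH4Cl
Reagents that add atoms: none
Why: Anti-Markovnikov hydroboration followed by the Brown organoborane alkylation of an α-bromo ketone, in which the hindered phenoxide deprotonates 6, the bromo enolate binds through carbon to the boron of 7 to give 8, a 1,2-metallate shift moves the primary alkyl group (the 9-BBN ring bonds migrate far more slowly) from boron to the α-carbon with loss of bromide, and the phenol released in the deprotonation then cleaves boron from the product, so a carbon that is normally an enolate nucleophile is joined to a nucleophilic boron-bound carbon and the product has no stereocentre.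

**Step 4**
Reactants: 9 1-(2,6-dimethoxyphenyl)-9-[4-(benzyloxy)phenyl]nonan-1-one
Product: 10 1-(2-hydroxy-6-methoxyphenyl)-9-(4-hydroxyphenyl)nonan-1-one (target)
Conditions: BCl3 (5 equiv), pentamethylbenzene (3 equiv), CH2Cl2, −78 to 0 °C; then 1 M HCl
Reagents that add atoms: none
Why: Lewis-acid ether cleavage, in which BCl3 held between the ketone oxygen and one ortho methoxy group removes only that methyl group (the six-membered boron chelate so formed protects the second methoxy group), while the same reagent ionises the aryl benzyl ether and pentamethylbenzene traps the benzyl cation by Friedel–Crafts alkylation, giving the achiral target.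

**Compound list**
1 | 1-(benzyloxy)-4-bromobenzene | Brc1ccc(OCc2ccccc2)cc1 | starting material
2 | 7-bromohept-1-ene | C=CCCCCCBr | starting material
3 | [4-(benzyloxy)phenyl]magnesium bromide | Br[Mg]c1ccc(OCc2ccccc2)cc1 | intermediate
4 | 1-(benzyloxy)-4-(hept-6-en-1-yl)benzene | C=CCCCCCc1ccc(OCc2ccccc2)cc1 | intermediate
5 | 1-(2,6-dimethoxyphenyl)ethan-1-one | CC(=O)c1c(OC)cccc1OC | starting material
6 | 2-bromo-1-(2,6-dimethoxyphenyl)ethan-1-one | O=C(CBr)c1c(OC)cccc1OC | intermediate
7 | 9-{7-[4-(benzyloxy)phenyl]heptyl}-9-borabicyclo[3.3.1]nonane | B1(CCCCCCCc2ccc(OCc3ccccc3)cc2)C2CCCC1CCC2 | intermediate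
8 | potassium {7-[4-(benzyloxy)phenyl]heptyl}[1-bromo-2-(2,6-dimethoxyphenyl)-2-oxoethyl]-9-boratabicyclo[3.3.1]nonane (racemic, transient) | [K+].COc1cccc(OC)c1C(=O)C(Br)[B-]1(CCCCCCCc2ccc(OCc3ccccc3)cc2)C2CCCC1CCC2 | intermediate
9 | 1-(2,6-dimethoxyphenyl)-9-[4-(benzyloxy)phenyl]nonan-1-one | COc1cccc(OC)c1C(=O)CCCCCCCCc1ccc(OCc2ccccc2)cc1 | intermediate
10 | 1-(2-hydroxy-6-methoxyphenyl)-9-(4-hydroxyphenyl)nonan-1-one | COc1cccc(O)c1C(=O)CCCCCCCCc1ccc(O)cc1 | target

**Step count**
Total steps: 4. Longest linear sequence: 3 (1 → 4 → 9 → 10, or 5 → 6 → 9 → 10).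

**Steps most likely to fail**

Step 3 is the riskiest. The bromo enolate can condense with itself before it finds boron, or the 1,2-shift can be slow. The fallback sets out from 4 and 6 and comes back at 9. It makes the same C2–C3 bond by a radical chain instead of a boron-ate shift. Heat 6 (1.5 equiv) with 4 and dilauroyl peroxide (added in portions) in refluxing 1,2-dichloroethane. This is a Kharasch bromine-atom-transfer addition: the electrophilic α-keto radical adds to the terminal alkene carbon and the secondary radical takes bromine from 6. The product is racemic 9-[4-(benzyloxy)phenyl]-4-bromo-1-(2,6-dimethoxyphenyl)nonan-1-one F1. The secondary bromide is then removed with (Me3Si)3SiH and AIBN in toluene at 80 °C to give 9.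

Step 2 is next. The ring positions para to each methoxy group are strongly activated, so nuclear bromination or dibromination may compete. The fallback sets out from 5 and comes back at 6. It fixes the reacting site first by making a discrete enol derivative. TMSOTf and Et3N in CH2Cl2 at 0 °C give {[1-(2,6-dimethoxyphenyl)ethenyl]oxy}(trimethyl)silane F2, isolated by non-aqueous work-up. This enol ether is far more nucleophilic than the ring and reacts with NBS in THF at −78 to 0 °C to give 6.

Step 4 is third. The ortho-demethylation may stall, the second methoxy group may be lost, or the free phenols may be C-benzylated. The fallback sets out from 9 and comes back at 10. It separates the two cleavages into orthogonal reactions. Hydrogenolysis (H2, 1 atm, Pd/C, EtOAc) removes only the benzyl group and gives 1-(2,6-dimethoxyphenyl)-9-(4-hydroxyphenyl)nonan-1-one F3. MgI2 (2.5 equiv) in toluene/Et2O at 80 °C then removes one ortho methyl group under magnesium chelation to the ketone, giving 10.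

**Further compounds**
F1 | step 3 | 9-[4-(benzyloxy)phenyl]-4-bromo-1-(2,6-dimethoxyphenyl)nonan-1-one (racemic) | COc1cccc(OC)c1C(=O)CCC(Br)CCCCCc1ccc(OCc2ccccc2)cc1
F2 | step 2 | {[1-(2,6-dimethoxyphenyl)ethenyl]oxy}(trimethyl)silane | C=C(O[Si](C)(C)C)c1c(OC)cccc1OC
F3 | step 4 | 1-(2,6-dimethoxyphenyl)-9-(4-hydroxyphenyl)nonan-1-one | COc1cccc(OC)c1C(=O)CCCCCCCCc1ccc(O)cc1
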